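**Retrosynthetic overview**
1. Numbering of the oxabicycle: C1 (methyl bridgehead), C2 (CHBr), C3, C4 (cyclohexyl bridgehead), C5, C6, O7. The feature used is that the five atoms C1–C2–C3–C4–O7 of the 7-oxabicyclo[2.2.1]heptane, with the heteroatom on C2, are a latent 3-oxyfuran, while the unsubstituted ethano bridge C5–C6 is a latent acrylate.
2. The endo C2–Br comes from exo diimide reduction of a C2=C3 alkenyl bromide, made from the C2 ketone that the silyl enol ether of the cycloadduct delivers. The C5 acyl group is removed by Barton decarboxylation.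
3. Key disconnection: C1–C6 and C4–C5 by a copper bis(oxazoline)-catalysed [4+2] of siloxyfuran 15 with acryloyl imide 16. Ring order: cyclohexane first, furan second, oxabicycle last.
4. Furan 15 comes from a furan-3(2H)-one, which comes from a 1,3-diketone made by Claisen condensation of ester 8 with the enolate of silylated acetoin.
5. Cyclohexane: an enantioselective Diels–Alder of a 2-siloxydiene with trifluoroethyl acrylate sets C1'. The gem-dimethyl group comes from cyclopropanation and ring opening, and the C4' bromide from an axial alcohol by Appel inversion.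

Key step: step 11

Remark on the chemistry: the carbinol configuration of acetoin is lost when the furan is formed, so racemic acetoin is used and 10–14 are mixtures at that one carbon. In step 2 the catalyst enantiomer is assigned from the accepted binding model for acrylates (a recalled sense, not verified here), and its antipode is used should the sense prove opposite.

**Route**

Step 1
Reactants: 1 3-methylbut-3-en-2-one
Product: 2 2-methyl-3-(triisopropylsilyloxy)buta-1,3-diene
Conditions: TIPSOTf, Et3N, Et2O, 0 °C to rt
Reagents that add atoms: triisopropylsilyl trifluoromethanesulfonate, CC(C)[Si](OS(=O)(=O)C(F)(F)F)(C(C)C)C(C)C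
Why: Soft enolisation and O-silylation of the only enolisable position (the acetyl methyl) should give the cross-conjugated 2-siloxydiene.

Step 2
Reactants: 2 2-methyl-3-(triisopropylsilyloxy)buta-1,3-diene; 3 2,2,2-trifluoroethyl acrylate
Product: 4 2,2,2-trifluoroethyl (1S)-3-methyl-4-(triisopropylsilyloxy)cyclohex-3-ene-1-carboxylate
Conditions: (R)-1-(2-methylphenyl)-3,3-diphenyltetrahydro-1H,3H-pyrrolo[1,2-c][1,3,2]oxazaborole (20 mol %), HNTf2 (20 mol %), CH2Cl2, −78 to −40 °C
Reagents that add atoms: none
Why: Enantioselective Diels–Alder reaction under a cationic oxazaborolidinium catalyst, in which the siloxy group directs the ester para to itself and the diene adds to the open face of the boron-bound acrylate, which sets C1 as S.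

Step 3
Reactants: 4 2,2,2-trifluoroethyl (1S)-3-methyl-4-(triisopropylsilyloxy)cyclohex-3-ene-1-carboxylate
Product: 5 2,2,2-trifluoroethyl (3S)-1-methyl-6-(triisopropylsilyloxy)bicyclo[4.1.0]heptane-3-carboxylate (both cyclopropane faces)
Conditions: Et2Zn, CH2I2, CH2Cl2, 0 °C to rt
Reagents that add atoms: diiodomethane, ICI
Why: Simmons–Smith cyclopropanation (Furukawa variant) of the electron-rich tetrasubstituted silyl enol ether should leave the ester untouched; the new ring-fusion centres are destroyed in step 4, so their configuration is irrelevant.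

Step 4
Reactants: 5 2,2,2-trifluoroethyl (3S)-1-methyl-6-(triisopropylsilyloxy)bicyclo[4.1.0]heptane-3-carboxylate
Product: 6 2,2,2-trifluoroethyl (1S)-3,3-dimethyl-4-oxocyclohexane-1-carboxylate
Conditions: TsOH·H2O (cat.), wet CHCl3, 50 °C
Reagents that add atoms: none
Why: Acid-mediated opening of the siloxycyclopropane by protonation at the CH2 carbon (Conia-type homoketonisation) should convert it into the second methyl group and release the ketone, giving the gem-dimethyl ketone regiospecifically.

Step 5
Reactants: 6 2,2,2-trifluoroethyl (1S)-3,3-dimethyl-4-oxocyclohexane-1-carboxylate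
Product: 7 2,2,2-trifluoroethyl (1S,4R)-4-hydroxy-3,3-dimethylcyclohexane-1-carboxylate (cis)
Conditions: LiBH(s-Bu)3, THF, −78 °C; then H2O
Reagents that add atoms: none
Why: Hindered-hydride reduction of the ketone in the chair that keeps the ester equatorial should proceed by equatorial attack, as with 3-oxo-4,4-dimethyl terpenoids, to give the axial alcohol cis to the ester without touching the ester at this temperature.

Step 6
Reactants: 7 2,2,2-trifluoroethyl (1S,4R)-4-hydroxy-3,3-dimethylcyclohexane-1-carboxylate
Product: 8 2,2,2-trifluoroethyl (1S,4S)-4-bromo-3,3-dimethylcyclohexane-1-carboxylate (trans)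
Conditions: CBr4, PPh3, toluene, 60 °C
Reagents that add atoms: carbon tetrabromide, BrC(Br)(Br)Br
Why: Appel reaction, in which bromide displaces the axial alkoxyphosphonium group by SN2 with inversion, should give the equatorial bromide trans to the ester and so set C4 as S.

Step 7
Reactants: 9 3-hydroxybutan-2-one (acetoin, racemic)
Product: 10 3-(tert-butyldimethylsilyloxy)butan-2-one
Conditions: TBSCl, imidazole, DMF, rt
Reagents that add atoms: tert-butyldimethylsilyl chloride, CC(C)(C)[Si](C)(C)Cl
Why: Standard silylation of a secondary alcohol protects the hydroxyl for the enolate chemistry that follows.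

Step 8
Reactants: 8 2,2,2-trifluoroethyl (1S,4S)-4-bromo-3,3-dimethylcyclohexane-1-carboxylate; 10 3-(tert-butyldimethylsilyloxy)butan-2-one
Product: 12 1-[(1S,4S)-4-bromo-3,3-dimethylcyclohexyl]-4-(tert-butyldimethylsilyloxy)pentane-1,3-dione, via lithium enolate 11 (not isolated)
Conditions: 10 (2.3 equiv), LiN(i-Pr)2 (2.2 equiv), THF, −78 °C; then 8, −78 to 0 °C; aq. NH4Cl
Reagents that add atoms: none
Why: Crossed Claisen condensation in which the kinetic methyl-side enolate acylates on the activated trifluoroethyl ester and a second equivalent of enolate deprotonates the diketone; the ketone enolate is too weak a base to epimerise the ester α-carbon and the locked equatorial neopentyl bromide has no anti hydrogen for elimination.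

Step 9
Reactants: 12 1-[(1S,4S)-4-bromo-3,3-dimethylcyclohexyl]-4-(tert-butyldimethylsilyloxy)pentane-1,3-dione
Product: 14 5-[(1S,4S)-4-bromo-3,3-dimethylcyclohexyl]-2-methylfuran-3(2H)-one, via hydroxy diketone 13 (not isolated)
Conditions: 2 M aq. HCl, THF, 40 °C
Reagents that add atoms: none
Why: Acid removes the silyl group, the freed hydroxyl adds to the distal carbonyl to form the five-membered hemiketal, and dehydration gives the furan-3(2H)-one (acid cyclodehydration of an α'-hydroxy-1,3-diketone).

Step 10
Reactants: 14 5-[(1S,4S)-4-bromo-3,3-dimethylcyclohexyl]-2-methylfuran-3(2H)-one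
Product: 15 5-[(1S,4S)-4-bromo-3,3-dimethylcyclohexyl]-3-(tert-butyldimethylsilyloxy)-2-methylfuran
Conditions: TBSOTf, Et3N, CH2Cl2, 0 °C
Reagents that add atoms: tert-butyldimethylsilyl trifluoromethanesulfonate, CC(C)(C)[Si](C)(C)OS(=O)(=O)C(F)(F)F
Why: Soft enolisation, in which O-silylation of the ketone and loss of the C2 proton aromatise the ring, should give the 3-siloxyfuran.

Step 11
Reactants: 15 5-[(1S,4S)-4-bromo-3,3-dimethylcyclohexyl]-3-(tert-butyldimethylsilyloxy)-2-methylfuran; 16 3-acryloyloxazolidin-2-one
Product: 17 3-{[(1R,4R,5R)-4-[(1S,4S)-4-bromo-3,3-dimethylcyclohexyl]-2-(tert-butyldimethylsilyloxy)-1-methyl-7-oxabicyclo[2.2.1]hept-2-en-5-yl]carbonyl}oxazolidin-2-one (endo acyl; overview numbering)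
Conditions: [Cu((R,R)-t-Bu-box)](SbF6)2 (10 mol %; box = 2,2'-(propane-2,2-diyl)bis[(4R)-4-tert-butyl-4,5-dihydrooxazole]; from CuCl2, ligand and AgSbF6), CH2Cl2, −78 to −50 °C; cold filtration through silica, used at once
Reagents that add atoms: none
Why: The two imide carbonyls chelate the square-planar divalent copper complex, which holds the acryloyl unit s-cis with one face blocked by a tert-butyl group, and the furan adds to the open face in an endo, asynchronous but concerted [4πs+2πs] cycloaddition. The closest known reaction type is the copper bis(oxazoline)-catalysed Diels–Alder reaction of furan itself with this imide, here applied to a more electron-rich 2,5-dialkyl-3-siloxyfuran. The six-membered carbocycle C1–C2–C3–C4–C5–C6 closes by intermolecular cycloaddition through the bonds C1–C6 and C4–C5, which at the same stroke turns the furan oxygen into the O7 bridge. C5 is set by the catalyst-controlled face of the dienophile (the R,R ligand is the mirror image of the complex that gives the 2S adduct with cyclopentadiene), and C1 and C4 follow from that face together with the endo orientation, which decides which furan face is used. The reaction needs orientation, endo mode and face selectivity: the siloxy group makes the methyl-bearing furan carbon the nucleophilic terminus so that it bonds to the acrylate β-carbon, chelation secures the endo mode at low temperature, and the ligand secures the face. Because the cyclohexane stereocentres are already fixed, any exo or wrong-face adduct is a diastereomer and can be removed by chromatography here or at ketone 22.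

Step 12
Reactants: 17 the cycloadduct
Product: 18 3-{[(1R,4S,5R)-4-[(1S,4S)-4-bromo-3,3-dimethylcyclohexyl]-1-methyl-2-oxo-7-oxabicyclo[2.2.1]hept-5-yl]carbonyl}oxazolidin-2-one
Conditions: 0.5 M aq. HCl, THF, 0 °C
Reagents that add atoms: none
Why: Mild acid hydrolysis of the silyl enol ether (protonation at C3, then desilylation) should place the ketone at C2 and, by saturating C2–C3, remove any possibility of cycloreversion.

Step 13
Reactants: 18 the keto imide
Product: 20 (1R,4S,5R)-4-[(1S,4S)-4-bromo-3,3-dimethylcyclohexyl]-1-methyl-2-oxo-7-oxabicyclo[2.2.1]heptane-5-carboxylic acid (overview numbering), via peroxy acid 19 (not isolated)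
Conditions: LiOH, 30 % H2O2, THF/H2O, 0 °C; aq. Na2SO3; then 1 M HCl to pH 2
Reagents that add atoms: hydrogen peroxide (as LiOOH), OO
Why: Hydroperoxide attacks the exocyclic imide carbonyl selectively even at this hindered acyl group and sulfite reduces the peroxy acid; the short reaction at 0 °C is chosen to spare the strained ketone from enolate-driven bridge opening or oxidation.

Step 14
Reactants: 20 the keto acid
Product: 22 (1R,4S)-4-[(1S,4S)-4-bromo-3,3-dimethylcyclohexyl]-1-methyl-7-oxabicyclo[2.2.1]heptan-2-one, via Barton ester 21 (not isolated)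
Conditions: N-hydroxypyridine-2-thione, DCC, DMAP (cat.), CH2Cl2, 0 °C to rt, dark; then t-BuSH, toluene, tungsten lamp, rt
Reagents that add atoms: none
Why: Barton decarboxylation, in which the C5 radical from the thiohydroxamate ester takes hydrogen from the thiol; it is run at the ketone stage so that no C2=C3 alkene is present to trigger homoallyl–cyclopropylcarbinyl rearrangement, and the alkyl bromide is inert to the thiyl chain.

Step 15
Reactants: 22 the bicyclic ketone
Product: 24 (1R,4R)-4-[(1S,4S)-4-bromo-3,3-dimethylcyclohexyl]-1-methyl-7-oxabicyclo[2.2.1]hept-2-en-2-yl trifluoromethanesulfonate, via potassium enolate 23 (not isolated)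
Conditions: KN(SiMe3)2, THF, −78 °C; PhNTf2, −78 to −40 °C
Reagents that add atoms: N-phenylbis(trifluoromethanesulfonimide), O=S(=O)(N(c1ccccc1)S(=O)(=O)C(F)(F)F)C(F)(F)F
Why: Kinetic enolisation can only occur toward C3 because C1 is quaternary, and trapping the enolate as the triflate at low temperature should outrun β-elimination of the oxygen bridge.

Step 16
Reactants: 24 the alkenyl triflate
Product: 25 (1R,4R)-2-bromo-4-[(1S,4S)-4-bromo-3,3-dimethylcyclohexyl]-1-methyl-7-oxabicyclo[2.2.1]hept-2-ene
Conditions: Pd2(dba)3 (cat.), t-BuBrettPhos, KBr, KF, 1,4-dioxane, 110 °C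
Reagents that add atoms: potassium bromide, [K+].[Br-]
Why: Palladium-catalysed triflate-to-bromide exchange (oxidative addition, halide exchange, and C–Br reductive elimination enforced by the bulky biarylphosphine) is a known reaction of alkenyl triflates, and the unactivated secondary alkyl bromide should not compete in oxidative addition.

Step 17
Reactants: 25 the alkenyl bromide
Product: 26 (1R,2R,4S)-2-bromo-4-[(1S,4S)-4-bromo-3,3-dimethylcyclohexyl]-1-methyl-7-oxabicyclo[2.2.1]heptane (target)
Conditions: KO2CN=NCO2K, AcOH, MeOH/CH2Cl2, 0 °C to rt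
Reagents that add atoms: none
Why: Diimide transfers two hydrogens syn and in concert to the strained alkene from the exo face (the oxygen-bridge side), so both new hydrogens are exo and the C2 bromine ends endo (2R), with neither C–Br bond reduced.

**Compound list**
1 | 3-methylbut-3-en-2-one | CC(=O)C(C)=C | starting material
2 | 2-methyl-3-(triisopropylsilyloxy)buta-1,3-diene | C=C(C)C(=C)O[Si](C(C)C)(C(C)C)C(C)C | intermediate
3 | 2,2,2-trifluoroethyl acrylate | C=CC(=O)OCC(F)(F)F | starting material
4 | 2,2,2-trifluoroethyl (1S)-3-methyl-4-(triisopropylsilyloxy)cyclohex-3-ene-1-carboxylate | O=C(OCC(F)(F)F)[C@@H]1CC(C)=C(O[Si](C(C)C)(C(C)C)C(C)C)CC1 | intermediate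
5 | 2,2,2-trifluoroethyl (3S)-1-methyl-6-(triisopropylsilyloxy)bicyclo[4.1.0]heptane-3-carboxylate (cyclopropane diastereomers) | O=C(OCC(F)(F)F)[C@@H]1CC2(C)CC2(O[Si](C(C)C)(C(C)C)C(C)C)CC1 | intermediate
6 | 2,2,2-trifluoroethyl (1S)-3,3-dimethyl-4-oxocyclohexane-1-carboxylate | O=C(OCC(F)(F)F)[C@@H]1CC(C)(C)C(=O)CC1 | intermediate
7 | 2,2,2-trifluoroethyl (1S,4R)-4-hydroxy-3,3-dimethylcyclohexane-1-carboxylate (cis) | O=C(OCC(F)(F)F)[C@@H]1CC(C)(C)[C@H](O)CC1 | intermediate
8 | 2,2,2-trifluoroethyl (1S,4S)-4-bromo-3,3-dimethylcyclohexane-1-carboxylate (trans) | O=C(OCC(F)(F)F)[C@@H]1CC(C)(C)[C@@H](Br)CC1 | intermediate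
9 | 3-hydroxybutan-2-one (racemic) | CC(O)C(C)=O | starting material
10 | 3-(tert-butyldimethylsilyloxy)butan-2-one (racemic) | CC(O[Si](C)(C)C(C)(C)C)C(C)=O | intermediate
11 | lithium 3-(tert-butyldimethylsilyloxy)but-1-en-2-olate (not isolated) | C=C([O-])C(C)O[Si](C)(C)C(C)(C)C.[Li+] | intermediate
12 | 1-[(1S,4S)-4-bromo-3,3-dimethylcyclohexyl]-4-(tert-butyldimethylsilyloxy)pentane-1,3-dione (both configurations at chain C4) | CC(O[Si](C)(C)C(C)(C)C)C(=O)CC(=O)[C@@H]1CC(C)(C)[C@@H](Br)CC1 | intermediate
13 | 1-[(1S,4S)-4-bromo-3,3-dimethylcyclohexyl]-4-hydroxypentane-1,3-dione (not isolated) | CC(O)C(=O)CC(=O)[C@@H]1CC(C)(C)[C@@H](Br)CC1 | intermediate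
14 | 5-[(1S,4S)-4-bromo-3,3-dimethylcyclohexyl]-2-methylfuran-3(2H)-one (both configurations at C2) | CC1OC(=CC1=O)[C@@H]2CC(C)(C)[C@@H](Br)CC2 | intermediate
15 | 5-[(1S,4S)-4-bromo-3,3-dimethylcyclohexyl]-3-(tert-butyldimethylsilyloxy)-2-methylfuran | CC1(C)C[C@@H](c2cc(O[Si](C)(C)C(C)(C)C)c(C)o2)CC[C@@H]1Br | intermediate
16 | 3-acryloyloxazolidin-2-one | C=CC(=O)N1CCOC1=O | starting material
17 | endo C5-acyl 2-siloxy-7-oxabicyclo[2.2.1]hept-2-ene cycloadduct (1R,4R,5R) | CC1(C)C[C@@H]([C@@]23[C@H](C(=O)N4CCOC4=O)C[C@@](C)(O2)C(O[Si](C)(C)C(C)(C)C)=C3)CC[C@@H]1Br | intermediate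
18 | C2-keto C5-endo imide (1R,4S,5R) | CC1(C)C[C@@H]([C@@]23[C@H](C(=O)N4CCOC4=O)C[C@@](C)(O2)C(=O)C3)CC[C@@H]1Br | intermediate
19 | C2-keto C5-endo peroxy acid (not isolated) | CC1(C)C[C@@H]([C@@]23[C@H](C(=O)OO)C[C@@](C)(O2)C(=O)C3)CC[C@@H]1Br | intermediate
20 | C2-keto C5-endo carboxylic acid (1R,4S,5R) | CC1(C)C[C@@H]([C@@]23[C@H](C(=O)O)C[C@@](C)(O2)C(=O)C3)CC[C@@H]1Br | intermediate
21 | 2-thioxopyridin-1(2H)-yl ester of 20 (Barton ester, not isolated) | CC1(C)C[C@@H]([C@@]23[C@H](C(=O)ON4C=CC=CC4=S)C[C@@](C)(O2)C(=O)C3)CC[C@@H]1Br | intermediate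
22 | (1R,4S)-4-[(1S,4S)-4-bromo-3,3-dimethylcyclohexyl]-1-methyl-7-oxabicyclo[2.2.1]heptan-2-one | CC1(C)C[C@@H]([C@@]23CC[C@@](C)(O2)C(=O)C3)CC[C@@H]1Br | intermediate
23 | potassium enolate of 22 (not isolated) | CC1(C)C[C@@H]([C@@]23CC[C@@](C)(O2)C([O-])=C3)CC[C@@H]1Br.[K+] | intermediate
24 | C2 alkenyl triflate (1R,4R) | CC1(C)C[C@@H]([C@@]23CC[C@@](C)(O2)C(OS(=O)(=O)C(F)(F)F)=C3)CC[C@@H]1Br | intermediate
25 | C2 alkenyl bromide (1R,4R) | CC1(C)C[C@@H]([C@@]23CC[C@@](C)(O2)C(Br)=C3)CC[C@@H]1Br | intermediate
26 | (1R,2R,4S)-2-bromo-4-[(1S,4S)-4-bromo-3,3-dimethylcyclohexyl]-1-methyl-7-oxabicyclo[2.2.1]heptane | CC1(C)C[C@@H]([C@@]23CC[C@@](C)(O2)[C@H](Br)C3)CC[C@@H]1Br | target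

**Step count**
Total steps: 17. Longest linear sequence: 16 (steps 1–6 and 8–17; step 7 is a one-step branch).

**Three steps most likely to fail**

Step 11 (key cycloaddition). What may go wrong: conjugate (Mukaiyama–Michael) addition of the silyl enol ether without the second bond closing; loss of endo or facial selectivity, which would give the diastereomeric bicycle; or Lewis-acid-induced ring opening or cycloreversion of the silyl enol ether adduct. Fallback, from 15: an uncatalysed thermal cycloaddition with acryloyl chloride (propylene oxide as acid scavenger, CH2Cl2, −20 °C to rt) should give the cycloadduct acid chloride F1 as a mixture of endo/exo and facial isomers. Aqueous THF then hydrolyses both the acid chloride and the enol ether to the keto acid mixture F2 (20 and its stereoisomers). Barton decarboxylation under the conditions of step 14, through the thiohydroxamate esters F3, makes the four acids converge on two ketones: 22 and its bridgehead diastereomer F4. These two are diastereomers because the cyclohexane centres are fixed, so chromatography should separate them, at the cost of half the material, and the route is rejoined at 22.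

Step 6 (Appel inversion). What may go wrong: anti elimination of the activated axial alcohol to the cyclohexene, or methyl migration from the neighbouring quaternary carbon, in place of substitution at the neopentyl position. Fallback, from 6 (steps 5 and 6 are bypassed): the ketone is converted with (PhO)3P, Br2 and Et3N (CH2Cl2, −60 °C to rt) into the alkenyl bromide 2,2,2-trifluoroethyl (1S)-4-bromo-5,5-dimethylcyclohex-3-ene-1-carboxylate F5. Radical hydrogenation by hydrogen-atom transfer (Mn(dpm)3, PhSiH3, t-BuOOH, i-PrOH, rt) should then add hydrogen to the CH terminus and deliver the second hydrogen to the α-bromo radical axially, anti to the axial methyl. This leaves the bromine equatorial and trans to the ester, and the route is rejoined at 8.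

Step 16 (triflate-to-bromide exchange). What may go wrong: slow C–Br reductive elimination at the strained bicyclic alkenyl palladium centre, protodetriflation, or thermal cycloreversion to a furan and ethylene at the temperature required. Fallback, from 24: stannylation catalysed by Pd(PPh3)4 with Me3SnSnMe3 and LiCl (THF, 60 °C) should give the alkenylstannane F6, and bromodestannylation with N-bromosuccinimide (CH2Cl2, 0 °C) should then give 25, where the route is rejoined.

**Further compounds**
F1 | step 11 | cycloadduct acid chloride (stereoisomer mixture at the bicycle) | CC1(C)C[C@@H](C23OC(C)(CC2C(Cl)=O)C(O[Si](C)(C)C(C)(C)C)=C3)CC[C@@H]1Br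
F2 | step 11 | C2-keto C5-carboxylic acid (stereoisomer mixture at the bicycle) | CC1(C)C[C@@H](C23OC(C)(CC2C(O)=O)C(=O)C3)CC[C@@H]1Br
F3 | step 11 | thiohydroxamate esters of F2 (stereoisomer mixture, not isolated) | CC1(C)C[C@@H](C23OC(C)(CC2C(=O)ON4C=CC=CC4=S)C(=O)C3)CC[C@@H]1Br
F4 | step 11 | (1S,4R)-4-[(1S,4S)-4-bromo-3,3-dimethylcyclohexyl]-1-methyl-7-oxabicyclo[2.2.1]heptan-2-one (bridgehead diastereomer of 22) | CC1(C)C[C@@H]([C@]23CC[C@](C)(O2)C(=O)C3)CC[C@@H]1Br
F5 | step 6 | 2,2,2-trifluoroethyl (1S)-4-bromo-5,5-dimethylcyclohex-3-ene-1-carboxylate | O=C(OCC(F)(F)F)[C@@H]1CC(C)(C)C(Br)=CC1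
F6 | step 16 | C2 trimethylstannyl alkene | CC1(C)C[C@@H]([C@@]23CC[C@@](C)(O2)C([Sn](C)(C)C)=C3)CC[C@@H]1Br
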